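The earlier runs and the new flask were generated by integration for substances that don't exist.

Target above 60.0% of the substrate charged is impossible in these four flasks if each target holds one first nucleophile, since the first nucleophile is the limiting reagent. Where that ratio of first nucleophile charged to substrate charged lies below one, I call it the roof.

in all of them: gas 95 mM (held)
- birch: substrate 1.5 M; first nucleophile 1.3 M; temperature 0 °C; run made earlier
- oak: substrate 1.5 M; first nucleophile 2 M; temperature 35 °C; run made earlier
- elm: substrate 2.2 M; first nucleophile 0.90 M; temperature 0 °C; run made earlier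
- Tuesday's: substrate 1.5 M; first nucleophile 0.900 M; temperature 65 °C; time 10 min
- Monday's: substrate 1.5 M; first nucleophile 0.900 M; temperature 35 °C; time 10 min
- Thursday's: substrate 1.5 M; first nucleophile 0.900 M; temperature 5 °C; time 10 min
- Saturday's: substrate 1.5 M; first nucleophile 0.900 M; at 5 °C until 2.0 min, from then on at 65 °C; time 10 min

| run | time / min | target / % |
|---|---|---|
| birch | 40.0 | 28.1 |
| birch | 80.0 | 45.8 |
| birch | 120 | 55.7 |
| birch | 150 | 61.6 |
| birch | 180 | 63.1 |
| oak | 3.00 | 47.3 |
| oak | 8.00 | 69.0 |
| oak | 20.0 | 76.0 |
| oak | 25.0 | 75.3 |
| oak | 40.0 | 75.1 |
| elm | 15.0 | 11.5 |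
| elm | 50.0 | 29.0 |
| elm | 90.0 | 36.8 |
| elm | 150 | 37.7 |
| elm | 180 | 37.9 |

(scatter of a reading: 0.5 percentage points)

- at the start none of the gas is in solution
- a reading or a percentage of target counts all its forms, free or not

- the best flask by amount of target, in percent of the substrate charged; "all alike" if 1.5 percentage points covers them all (Tuesday's / Monday's / Thursday's / Saturday's / all alike)
- amount of target at the end, in percent of the substrate charged, Tuesday's
- amount of target at the end, in percent of the substrate charged, Monday's
- amount of target at the end, in percent of the substrate charged, Thursday's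
- amount of target at the end, in percent of the substrate charged, Saturday's

Why believe the roof? Look at elm. Its roof is 40.9%, and its readings flatten at 37.9%, just below.

Then why does oak stop at 75.1%? In oak the ratio is 133%, above one, so there substrate is the limiting reagent, and by subtraction 0.873 M of first nucleophile is not in the target read. So a quarter of oak's substrate is not in target at that reading, and these readings do not say where it stands.

But a roof is no estimate. How full is it in Monday's after 10 min? I let the first nucleophile decay pseudo-first-order, with substrate held at half its charge. Oak's first reading, set against its plateau, gives the speed per unit of nucleophile. Scaled to Monday's time and substrate, that gives an exponent of 1.51. So my Monday's figure is the roof times one minus the exponential of that, 46.7%.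

And the cold flask? Birch held 28.1% after 40.0 min, so Thursday's, in 10 min, should sit low. The hot flasks? Tuesday's 65 °C lies beyond the readings, which end at 35 °C. I hold Tuesday's and Saturday's under the roof and say no more.

The forecast, which held that "oak stalls with both reagents left", gave 37.5% for Tuesday's, 41% for Monday's against my 46.7%, 11% for Thursday's and 37.5% for Saturday's, and named Monday's as best.

The flasks gave 28.3% in Tuesday's, 45.2% in Monday's, 13.3% in Thursday's and 28.1% in Saturday's, so Monday's is best.

    substrate + target → side product (k = 6.45 × 10⁻⁴ L mol⁻¹ s⁻¹, Ea = 59.0 kJ mol⁻¹)
    second nucleophile + intermediate → other capture product (k = 4.91 L mol⁻¹ s⁻¹, Ea = 53.0 kJ mol⁻¹)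
    crystals ⇌ target, rate k3*(cs3 - [target]) while solid is left; crystals form when [target] > cs3 (solubility = 0.170 M, k = 0.0708 s⁻¹)
    gas ⇌ second nucleophile, rate k4*(csat - [second nucleophile]) (kL = 2.67 s⁻¹)
    substrate ⇌ intermediate (K = 0.00515, k = 0.00734 s⁻¹, Ea = 75.0 kJ mol⁻¹, ΔH = −51.0 kJ mol⁻¹)
    first nucleophile + intermediate → target (k = 1.48 L mol⁻¹ s⁻¹, Ea = 39.0 kJ mol⁻¹)
    (constants at 35 °C)

At 10.0 min in Monday's, first nucleophile uses intermediate at 0.57 of the rate at which second nucleophile does, with 20% of its own charge left. Monday's target stands at 45.2% under its roof of 60.0%, beside 33.7% of other capture product. A neighbour of Monday's charged with 2.5 M of substrate has a roof of 36.0% and gives 31.4% of target.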